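**Retrosynthetic overview**

- The strategy rests on two features of the indole: on the pyrrole ring, C3 carries the methylsulfanyl group next to the bromine-bearing C2, and on the benzene ring the bromines sit at C4 and C6.
- C2–Br is traced back to a lactam carbonyl, so the last step is deoxybromination of 4,6-dibromo-3-(methylsulfanyl)oxindole with POBr3.
- The N1–C2 bond comes from lactamisation of an ortho-amino arylacetic ester, which closes the five-membered ring.
- The C3–C3a bond comes from a Gassman azasulfonium ylide [2,3]-sigmatropic rearrangement that brings in the sulfur and the ester carbon together. The aniline is 3,5-dibromoaniline, whose two ortho carbons are equivalent.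
- Ring order: the benzene ring is bought with both bromines; the pyrrole ring is closed second and aromatised last.

Key step: step 1

Remark on the chemistry: the one sp3 carbon of the amino ester and of the oxindole is formed racemic and is left uncontrolled, because it becomes the planar C3 of the target. The species formed before the amino ester are kept cold in one flask and are not isolated.

**Route**

Step 1
Reactants: 1 3,5-dibromoaniline; 2 tert-butyl hypochlorite; 3 ethyl 2-(methylsulfanyl)acetate
Product: 8 ethyl 2-(2-amino-4,6-dibromophenyl)-2-(methylsulfanyl)acetate (racemic), via N-chloro-3,5-dibromoaniline 4 (not isolated), via azasulfonium chloride 5 (not isolated), via azasulfonium ylide 6 (not isolated), via ortho-dienimine 7 (not isolated)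
Conditions: t-BuOCl (1.0 equiv), CH2Cl2, −65 °C; then 3 (1.1 equiv), −65 °C, 1 h; then Et3N (1.1 equiv), −65 °C to rt; aqueous work-up
Reagents that add atoms: ethyl 2-(methylsulfanyl)acetate (compound 3), CCOC(=O)CSC
Why: t-BuOCl should chlorinate only the nitrogen of 1 (the two bromines and the low temperature hold back ring chlorination) to give 4, whose N–Cl bond is then attacked at nitrogen by the sulfur of 3 to give azasulfonium chloride 5. Et3N removes the acidic proton between sulfur and the ester, and the stabilised ylide 6 bonds through its carbanion carbon to the ortho ring carbon in a five-membered cyclic transition state while the S–N bond breaks ([2,3]-sigmatropic shift of Sommelet–Hauser type), after which dienimine 7 re-aromatises to aniline 8 by a proton shift. This is the Gassman oxindole synthesis, which applies directly to this substrate class. No ring is closed here: the new bond is the future C3–C3a bond, and the five-membered lactam is closed in step 2. The new sp3 carbon is formed racemic with nothing to control it, which is acceptable because it becomes the planar C3 of the indole. The step needs ortho selectivity and a single regioisomer: the concerted geometry cannot reach the para carbon and the two ortho carbons of 1 are equivalent by symmetry, so only the 4,6-dibromo pattern can arise, while using exactly one equivalent of 2, consumed before 3 is added, keeps the thioether from being chlorinated.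

Step 2
Reactants: 8 ethyl 2-(2-amino-4,6-dibromophenyl)-2-(methylsulfanyl)acetate (racemic, crude)
Product: 9 4,6-dibromo-3-(methylsulfanyl)indolin-2-one (racemic)
Conditions: 2 M aq HCl, Et2O–THF, rt (50 °C if slow)
Reagents that add atoms: none
Why: Acid-promoted intramolecular aminolysis of the ester by the ortho amino group (5-exo-trig lactamisation, the closing stage of the Gassman oxindole synthesis) should be favoured because nucleophile and ester are held next to each other on the ring, and the C3 centre stays racemic since no chiral influence is present.

Step 3
Reactants: 9 4,6-dibromo-3-(methylsulfanyl)indolin-2-one (racemic); 10 phosphorus oxybromide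
Product: 12 2,4,6-tribromo-3-methylsulfanyl-1H-indole, via indol-2-yl dibromophosphate 11 (not isolated)
Conditions: POBr3 (2 equiv), ClCH2CH2Cl, 80 °C; then ice-cold aq NaHCO3
Reagents that add atoms: phosphorus oxybromide, O=P(Br)(Br)Br
Why: The C3–H, acidified by the sulfur, the aryl ring and the carbonyl, lets the lactam react as its 2-hydroxyindole tautomer, which POBr3 should O-phosphorylate to 11 before bromide displaces the phosphate at C2 by addition–elimination with aromatisation, the known POBr3 deoxybromination of oxindoles to 2-bromoindoles; the aryl bromides and the thioether are inert to the reagent and the racemic centre becomes planar.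

**Compound list**

1 | 3,5-dibromoaniline | Nc1cc(Br)cc(Br)c1 | starting material
2 | tert-butyl hypochlorite | CC(C)(C)OCl | starting material
3 | ethyl 2-(methylsulfanyl)acetate | CCOC(=O)CSC | starting material
4 | N-chloro-3,5-dibromoaniline | ClNc1cc(Br)cc(Br)c1 | intermediate
5 | (3,5-dibromoanilino)(2-ethoxy-2-oxoethyl)methylsulfonium chloride (azasulfonium chloride) | CCOC(=O)C[S+](C)Nc1cc(Br)cc(Br)c1.[Cl-] | intermediate
6 | (3,5-dibromoanilino)(methyl)sulfonium (ethoxycarbonyl)methylide (azasulfonium ylide) | CCOC(=O)[CH-][S+](C)Nc1cc(Br)cc(Br)c1 | intermediate
7 | ethyl 2-(2,4-dibromo-6-iminocyclohexa-2,4-dien-1-yl)-2-(methylsulfanyl)acetate (transient ortho-dienimine, mixture of stereoisomers) | CCOC(=O)C(SC)C1C(=N)C=C(Br)C=C1Br | intermediate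
8 | ethyl 2-(2-amino-4,6-dibromophenyl)-2-(methylsulfanyl)acetate (racemic) | CCOC(=O)C(SC)c1c(N)cc(Br)cc1Br | intermediate
9 | 4,6-dibromo-3-(methylsulfanyl)indolin-2-one (racemic) | CSC1C(=O)Nc2cc(Br)cc(Br)c12 | intermediate
10 | phosphorus oxybromide | O=P(Br)(Br)Br | starting material
11 | 4,6-dibromo-3-(methylsulfanyl)-1H-indol-2-yl phosphorodibromidate | CSc1c(OP(=O)(Br)Br)[nH]c2cc(Br)cc(Br)c12 | intermediate
12 | 2,4,6-tribromo-3-methylsulfanyl-1H-indole | CSc1c(Br)[nH]c2cc(Br)cc(Br)c12 | target

**Step count**

Total steps: 3. Longest linear sequence: 3 steps (1 to 8 to 9 to 12).

**Steps most likely to fail**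

Step 1. The weakly nucleophilic aniline may be N-chlorinated slowly or twice, and hypochlorite left over would then chlorinate the thioether, so the azasulfonium salt would not form cleanly. The fallback sets out from 3 and 1 and comes back at 5. It inverts the polarity of the S–N bond formation. Sulfide 3 is treated with SO2Cl2 in CH2Cl2 at −78 °C to give chloro(2-ethoxy-2-oxoethyl)(methyl)sulfonium chloride F1. Aniline 1 and 1,8-bis(dimethylamino)naphthalene as acid acceptor are then added at −78 °C, and attack of the aniline nitrogen on the chlorosulfonium sulfur should give azasulfonium chloride 5. Addition of Et3N and warming then continue as in step 1.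

Step 3. Displacement of the phosphate by bromide at C2 may be slow, and the acid generated may cause migration or loss of the methylsulfanyl group before the 2-bromoindole is formed. The fallback sets out from 9 and comes back at 12. The lactam is reduced with BH3·THF in THF (0 °C to reflux), the known borane reduction of oxindoles to indoles, to give 4,6-dibromo-3-(methylsulfanyl)-1H-indole F3. One equivalent of N-bromosuccinimide in CH2Cl2 at 0 °C should then brominate C2, the only free carbon of the pyrrole ring, as in the known C2 halogenation of 3-substituted indoles, to give 12.

Step 2. Ring closure may stall because the aniline nitrogen, meta to two bromines, is a poor nucleophile, so that ester hydrolysis without cyclisation competes. The fallback sets out from 8 and comes back at 9. The ester is saponified with LiOH in THF–H2O and the mixture is acidified with dilute HCl to give 2-(2-amino-4,6-dibromophenyl)-2-(methylsulfanyl)acetic acid F2. The acid is then activated with N-ethyl-N'-(3-dimethylaminopropyl)carbodiimide hydrochloride in CH2Cl2 at rt, so that the amine closes the lactam on the O-acylisourea to give 9.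

**Further compounds**

F1 | step 1 | chloro(2-ethoxy-2-oxoethyl)(methyl)sulfonium chloride | CCOC(=O)C[S+](C)Cl.[Cl-]
F2 | step 2 | 2-(2-amino-4,6-dibromophenyl)-2-(methylsulfanyl)acetic acid (racemic) | CSC(C(=O)O)c1c(N)cc(Br)cc1Br
F3 | step 3 | 4,6-dibromo-3-(methylsulfanyl)-1H-indole | CSc1c[nH]c2cc(Br)cc(Br)c12
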